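**Plan**
1. Retrosynthetic cuts: (i) the four O–benzyl bonds of a protected precursor. (ii) Both ring C–O bonds, O1–C2 and O1–C5, with C2 rejoined to C5, so that the oxolane contracts to cyclobutane 10. (iii) The two C(=O)–aryl bonds of the dioxygenated benzoyl groups. (iv) The cyclobutane bonds C3–C4 and C2–C5, back to two p-coumarate units.
2. Enabling feature: C2 and C5, the ring carbons flanking O1, each carry a 4-hydroxyphenyl ring. In 10 they are bonded directly, so a strained C–C σ-bond lies between two para-phenols. Two-electron oxidation breaks it to a bis(p-quinone methide), which takes up one water molecule as O1.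
3. Forward order: two coumarate units are tied to a 1,8-naphthalenediol template (temporary ring). The cyclobutane is closed by [2+2] photocycloaddition, the template is exchanged for Weinreb amides, and the aroyl groups are added. The four-membered ring is then expanded to the oxolane and the benzyl groups are removed.
4. Stereochemistry: C3/C4 cis comes from the syn head-to-head templated photodimerisation and is kept to the end. C2/C5 are set in the ring expansion, each aryl trans to the neighbouring aroyl group.

Key step: step 6

Remark on the chemistry: the descriptors (2R,3R,4S,5S) describe a meso compound (mirror plane through O1 and the midpoint of C3–C4; 2,3-trans, 3,4-cis, 4,5-trans). No absolute stereocontrol is therefore needed and only the relative configuration is controlled.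

**Step 1**
Reactants: 1 (E)-4-acetoxycinnamic acid; 2 1,8-dihydroxynaphthalene
Product: 3 naphthalene-1,8-diyl bis[(E)-3-(4-acetoxyphenyl)prop-2-enoate]
Conditions: 1 (2.1 equiv), DCC (2.2 equiv), DMAP (cat.), CH2Cl2, 0 °C → rt
Reagents that add atoms: none
Why: Steglich esterification, in which the DCC/DMAP-activated acid acylates both peri-hydroxyl groups of 2 under neutral conditions that leave the aryl acetates alone; no stereocentre is formed.

**Step 2**
Reactants: 3 naphthalene-1,8-diyl bis[(E)-3-(4-acetoxyphenyl)prop-2-enoate]
Product: 4 cyclic naphthalene-1,8-diyl (1R,2S,3R,4S)-3,4-bis(4-acetoxyphenyl)cyclobutane-1,2-dicarboxylate (meso β-truxinate pattern: acyl/acyl cis, aryl/aryl cis, acyl/aryl trans)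
Conditions: hν (medium-pressure Hg lamp, Pyrex, λ > 300 nm), powdered crystalline solid between glass plates, rt, remixed periodically
Reagents that add atoms: none
Why: Template-directed [2+2] photocycloaddition of cinnamates, in which the peri positions hold the two E-alkenes parallel, head to head and within about 4 Å, so that suprafacial addition should set all four stereocentres at once (E-geometry puts each aryl trans to its acyl neighbour, syn stacking puts acyl/acyl and aryl/aryl cis).

**Step 3**
Reactants: 4 template-bound β-truxinate
Product: 5 (1R,2S,3R,4S)-3,4-bis(4-hydroxyphenyl)-N1,N2-dimethoxy-N1,N2-dimethylcyclobutane-1,2-dicarboxamide (meso)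
Conditions: MeNH(OMe)·HCl (8 equiv), AlMe3 (8 equiv), CH2Cl2, 0 °C → rt; 1 M HCl quench, 0 °C
Reagents that add atoms: N,O-dimethylhydroxylamine hydrochloride, CNOC.Cl
Why: Aluminium-amide aminolysis of esters (Weinreb amidation), in which the non-basic reagent attacks all four activated aryl ester groups, so the template and both acetates leave in one operation without enolisation at C1/C2.

**Step 4**
Reactants: 6 4-bromoresorcinol
Product: 7 2,4-bis(benzyloxy)-1-bromobenzene
Conditions: BnBr (2.2 equiv), K2CO3 (3 equiv), DMF, rt → 50 °C
Reagents that add atoms: benzyl bromide, BrCc1ccccc1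
Why: Williamson ether synthesis on both phenoxides with a reactive benzylic halide; the aryl bromide is inert under these conditions.

**Step 5**
Reactants: 7 2,4-bis(benzyloxy)-1-bromobenzene; 5 bis(Weinreb amide) bis(phenol)
Product: 10 [(1R,2S,3R,4S)-3,4-bis(4-hydroxyphenyl)cyclobutane-1,2-diyl]bis{[2,4-bis(benzyloxy)phenyl]methanone}, via aryllithium 8 (not isolated), via tetralithium bis-hemiaminal adduct 9 (not isolated)
Conditions: 7 (4.6 equiv), n-BuLi (4.5 equiv), THF, −78 °C; then 5 in THF, −78 → −40 °C; AcOH/THF quench at −78 °C
Reagents that add atoms: none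
Why: Bromine–lithium exchange followed by Weinreb ketone synthesis, in which two equivalents of 8 mask the phenols as lithium phenoxides, the chelated adduct 9 holds both carbonyl carbons at the ketone level until the cold acidic quench, and the low temperature avoids enolisation so that the cis relation at C1/C2 is kept.

**Step 6**
Reactants: 10 cyclobutane diketone bis(phenol)
Product: 13 [(2R,3R,4S,5S)-2,5-bis(4-hydroxyphenyl)oxolane-3,4-diyl]bis{[2,4-bis(benzyloxy)phenyl]methanone}, via bis(p-quinone methide) 11 (not isolated), via carbinol quinone methide 12 (not isolated)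
Conditions: DDQ (1.0 equiv), acetone/H2O 5:1 (0.01 M), 0 °C → rt, dark
Reagents that add atoms: water, O
Why: DDQ takes two electrons and two protons from the pair of phenols: as one phenol is oxidised the other pushes through the strained C–C bond joining the two aryl-bearing ring carbons (a vinylogous Grob-type fragmentation driven by about 26 kcal/mol of ring strain), and the cyclobutane opens to the bis(p-quinone methide) 11. Water adds 1,6 to one of the two enantiotopic quinone methides to give carbinol 12, whose hydroxyl group closes the oxolane by a 5-exo-trig oxa-1,6-addition to the second quinone methide, so the net result is insertion of one oxygen atom into the four-membered ring. The closest known reaction types are the oxidative ring opening of 1,2-bis(4-hydroxyaryl)cyclobutanes to bis(quinone methides) with capture by water or hydroxyl groups, and the hydration of 8,8'-linked bis(quinone methides) to 2,5-diaryloxolanes. C3 and C4 are spectators and keep the cis relation from step 2, C2 is set by 1,2-induction from C3 in the water addition and C5 by the envelope transition state of the closure, each aryl going trans to the neighbouring aroyl group, and because p-hydroxybenzyl ethers re-ionise to quinone methides under the weak acid DDQH2 a wrong C2 or C5 epimer should drain into the least crowded 2,3-trans-3,4-cis-4,5-trans isomer. Site selectivity for this C–C bond over a benzylic C–H bond or the aryl-carbon/acyl-carbon ring bond is secured by the face-to-face cis-diaryl conformation, in which the bond lies parallel to both aryl π-systems while the benzylic C–H bonds lie near the aryl planes, and by the second phenol, which stabilises the developing charge far better than an α-keto carbon could. Chemoselectivity is secured by O-benzylation and acyl deactivation of the resorcinol rings (no oxidation there and no flavanone-type closure by a 2'-hydroxyl group) and by base-free, water-rich, dilute conditions that favour hydration over tautomerisation of 11 or oligomerisation.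

**Step 7**
Reactants: 13 tetrabenzyl oxolane
Product: 14 [(2R,3R,4S,5S)-2,5-bis(4-hydroxyphenyl)oxolane-3,4-diyl]bis[(2,4-dihydroxyphenyl)methanone] (target, meso)
Conditions: H2 (1 atm), 10% Pd/C, EtOAc/MeOH 1:1, rt, stopped after uptake of 4 equiv H2
Reagents that add atoms: none
Why: Hydrogenolysis of aryl benzyl ethers, whose primary O–CH2Ph bonds should be cleaved much faster than the hindered secondary ring C–O bonds or the aryl ketones are reduced, in a neutral medium that leaves all four stereocentres untouched.

**Compound list**
1 | (E)-4-acetoxycinnamic acid | CC(=O)Oc1ccc(/C=C/C(=O)O)cc1 | starting material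
2 | 1,8-dihydroxynaphthalene | Oc1cccc2cccc(O)c12 | starting material
3 | naphthalene-1,8-diyl bis[(E)-3-(4-acetoxyphenyl)prop-2-enoate] | CC(=O)Oc1ccc(/C=C/C(=O)Oc2cccc3cccc(OC(=O)/C=C/c4ccc(OC(C)=O)cc4)c23)cc1 | intermediate
4 | cyclic naphthalene-1,8-diyl (1R,2S,3R,4S)-3,4-bis(4-acetoxyphenyl)cyclobutane-1,2-dicarboxylate (meso) | O=C1Oc2cccc3cccc(c23)OC(=O)[C@@H]4[C@H]1[C@@H](c1ccc(OC(C)=O)cc1)[C@H]4c1ccc(OC(C)=O)cc1 | intermediate
5 | (1R,2S,3R,4S)-3,4-bis(4-hydroxyphenyl)-N1,N2-dimethoxy-N1,N2-dimethylcyclobutane-1,2-dicarboxamide (meso) | CON(C)C(=O)[C@@H]1[C@H](C(=O)N(C)OC)[C@@H](c2ccc(O)cc2)[C@H]1c1ccc(O)cc1 | intermediate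
6 | 4-bromoresorcinol | Oc1ccc(Br)c(O)c1 | starting material
7 | 2,4-bis(benzyloxy)-1-bromobenzene | Brc1ccc(OCc2ccccc2)cc1OCc1ccccc1 | intermediate
8 | [2,4-bis(benzyloxy)phenyl]lithium (not isolated) | [Li]c1ccc(OCc2ccccc2)cc1OCc1ccccc1 | intermediate
9 | tetralithium bis(hemiaminal alkoxide) bis(phenoxide) adduct, hemiaminal carbons undefined (not isolated) | [Li]OC(N(C)OC)(c1ccc(OCc2ccccc2)cc1OCc1ccccc1)[C@@H]1[C@H](C(O[Li])(N(C)OC)c2ccc(OCc3ccccc3)cc2OCc2ccccc2)[C@@H](c2ccc(O[Li])cc2)[C@H]1c1ccc(O[Li])cc1 | intermediate
10 | [(1R,2S,3R,4S)-3,4-bis(4-hydroxyphenyl)cyclobutane-1,2-diyl]bis{[2,4-bis(benzyloxy)phenyl]methanone} (meso) | O=C(c1ccc(OCc2ccccc2)cc1OCc1ccccc1)[C@@H]1[C@H](C(=O)c2ccc(OCc3ccccc3)cc2OCc2ccccc2)[C@@H](c2ccc(O)cc2)[C@H]1c1ccc(O)cc1 | intermediate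
11 | meso-(2R,3S)-2,3-bis[2,4-bis(benzyloxy)benzoyl]-1,4-bis(4-oxocyclohexa-2,5-dien-1-ylidene)butane (not isolated) | O=C1C=CC(C=C1)=C[C@H](C(=O)c1ccc(OCc2ccccc2)cc1OCc1ccccc1)[C@H](C(=O)c1ccc(OCc2ccccc2)cc1OCc1ccccc1)C=C1C=CC(=O)C=C1 | intermediate
12 | monohydrate of 11: benzylic carbinol with one remaining quinone methide, racemic, one enantiomer drawn (not isolated) | Oc1ccc(cc1)[C@H](O)[C@H](C(=O)c1ccc(OCc2ccccc2)cc1OCc1ccccc1)[C@H](C(=O)c1ccc(OCc2ccccc2)cc1OCc1ccccc1)C=C1C=CC(=O)C=C1 | intermediate
13 | [(2R,3R,4S,5S)-2,5-bis(4-hydroxyphenyl)oxolane-3,4-diyl]bis{[2,4-bis(benzyloxy)phenyl]methanone} (meso) | O=C(c1ccc(OCc2ccccc2)cc1OCc1ccccc1)[C@@H]1[C@H](C(=O)c2ccc(OCc3ccccc3)cc2OCc2ccccc2)[C@@H](c2ccc(O)cc2)O[C@H]1c1ccc(O)cc1 | intermediate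
14 | [(2R,3R,4S,5S)-2,5-bis(4-hydroxyphenyl)oxolane-3,4-diyl]bis[(2,4-dihydroxyphenyl)methanone] (CNP0237262.1, meso) | O=C(c1ccc(O)cc1O)[C@@H]1[C@H](C(=O)c2ccc(O)cc2O)[C@@H](c2ccc(O)cc2)O[C@H]1c1ccc(O)cc1 | target

**Step count**
Total step count: 7. Longest linear sequence: 6 (steps 1, 2, 3, 5, 6, 7).

**Steps most likely to fail**

1. Step 6.
   - Several processes may intervene: tautomerisation of the quinone methides by loss of the acidic proton α to the ketone, capture of a quinone methide by the enol oxygen of the neighbouring aroyl group, phenol/quinone methide oligomerisation, or further oxidation at the new benzylic ether positions.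
   - The fallback moves the ring expansion forward to the amide oxidation level, where the α-protons are far less acidic and no enolisable aryl ketone is present. It sets out from 5.
   - Oxidation with DDQ in aqueous acetone should give the oxolane bis(Weinreb amide) F1.
   - This is treated at −78 °C with an excess of aryllithium 8, two equivalents again serving to mask the phenols, and quenched cold with AcOH. That comes back to the route at 13.

2. Step 5.
   - Several processes may intervene: incomplete second addition at the crowded cis-vicinal amide, attack of the first alkoxide on the neighbouring amide followed by over-addition, base-induced epimerisation at C1/C2, or phenoxide-driven opening of the donor–acceptor ring bond on warming.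
   - The fallback replaces carbanion addition by a base-free acyl cross-coupling. It sets out from 4.
   - AlMe3/EtSH in CH2Cl2 should remove the template and acetates and give the bis(S-ethyl thioester) F2.
   - Aryllithium 8 is trapped with B(OiPr)3 and hydrolysed to the arylboronic acid F3.
   - A Liebeskind–Srogl coupling of the two (Pd2(dba)3, tri(2-furyl)phosphine, CuTC, THF, 50 °C) comes back to the route at 10.

3. Step 2.
   - Several processes may intervene: E/Z isomerisation, photo-Fries rearrangement of the aryl esters, or a crystal form in which the reaction stalls.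
   - The fallback replaces the covalent template by topochemical (crystal-packing) control. It sets out from 1.
   - Esterification with 4-nitrophenol (DCC, DMAP) gives the activated ester F4, a type of cinnamate that tends to pack in translation-related head-to-head stacks.
   - Irradiation of its crystals should give the open-chain β-truxinate diester F5.
   - The aluminium-amide aminolysis of step 3 then comes back to the route at 5.

**Further compounds**
F1 | step 6 | (2R,3R,4S,5S)-2,5-bis(4-hydroxyphenyl)-N3,N4-dimethoxy-N3,N4-dimethyloxolane-3,4-dicarboxamide (meso) | CON(C)C(=O)[C@@H]1[C@H](C(=O)N(C)OC)[C@@H](c2ccc(O)cc2)O[C@H]1c1ccc(O)cc1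
F2 | step 5 | S,S'-diethyl (1R,2S,3R,4S)-3,4-bis(4-hydroxyphenyl)cyclobutane-1,2-bis(carbothioate) (meso) | CCSC(=O)[C@@H]1[C@H](C(=O)SCC)[C@@H](c2ccc(O)cc2)[C@H]1c1ccc(O)cc1
F3 | step 5 | [2,4-bis(benzyloxy)phenyl]boronic acid | OB(O)c1ccc(OCc2ccccc2)cc1OCc1ccccc1
F4 | step 2 | 4-nitrophenyl (E)-3-(4-acetoxyphenyl)prop-2-enoate | CC(=O)Oc1ccc(/C=C/C(=O)Oc2ccc(cc2)[N+](=O)[O-])cc1
F5 | step 2 | bis(4-nitrophenyl) (1R,2S,3R,4S)-3,4-bis(4-acetoxyphenyl)cyclobutane-1,2-dicarboxylate (meso) | O=C(Oc1ccc(cc1)[N+](=O)[O-])[C@@H]1[C@H](C(=O)Oc2ccc(cc2)[N+](=O)[O-])[C@@H](c2ccc(OC(C)=O)cc2)[C@H]1c1ccc(OC(C)=O)cc1
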